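**Retrosynthetic overview** (target labels: C1 = aryl-bearing quaternary carbon, C2 = CH(CH3), C3 = bromomethylidene carbon, C4/C5 = ring CH2)
1. Target 18 ⇐ para-bromination of phenol 17 ⇐ stereoretentive bromodeboronation of (E)-alkenyl boronate 15 ⇐ boron-Wittig on ketone 12.
2. Ketone 12 ⇐ C2–C3 ring closure by titanium-mediated keto ester coupling of 10; the C2–H is put in last, by kinetic protonation of enol ether 11.
3. Keto ester 10 ⇐ Wacker oxidation of ester 9; key disconnection C1–C5: zinc ester homoenolate 8 plus the γ-carbon of Z-allylic phosphate 6 (copper-catalysed asymmetric SN2'), which sets C1.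
4. Phosphate 6 ⇐ 4,7-dimethylcoumarin 1 (lactone reduction, phenol MOM protection, phosphorylation).
5. Ring order: the aromatic ring is bought with the coumarin; the cyclopentane is the only ring formed (step 6).

Assumption: the enantiomer of the chiral NHC ligand used in step 4 is the one that delivers (R)-9 (sense of induction assigned by analogy, to be confirmed at ketone 12), and all numbered starting materials are taken as commercial.

**Step 1**
Reactants: 1 4,7-dimethylcoumarin
Product: 2 (2Z)-3-(2-hydroxy-4-methylphenyl)but-2-en-1-ol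
Conditions: iBu2AlH (4 equiv), CH2Cl2, −78 → 0 °C; aq. KNaC4H4O6 work-up (kept neutral)
Reagents that add atoms: none
Why: Hydride reduction of the lactone (1,2-reduction through the lactol) opens the coumarin to the allylic alcohol and the free phenol, and the Z geometry of the trisubstituted alkene is inherited from the ring, with no stereocenter formed.

**Step 2**
Reactants: 2 (2Z)-3-(2-hydroxy-4-methylphenyl)but-2-en-1-ol; 3 chloromethyl methyl ether
Product: 4 (2Z)-3-[2-(methoxymethoxy)-4-methylphenyl]but-2-en-1-ol
Conditions: MOMCl (1.1 equiv), K2CO3 (2 equiv), acetone, 0 °C → rt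
Reagents that add atoms: chloromethyl methyl ether 3, COCCl
Why: Williamson-type O-alkylation in which K2CO3 deprotonates only the phenol (pKa about 10), so the MOM group goes on the phenol oxygen and the allylic alcohol stays free.

**Step 3**
Reactants: 4 (2Z)-3-[2-(methoxymethoxy)-4-methylphenyl]but-2-en-1-ol; 5 diethyl chlorophosphate
Product: 6 diethyl (2Z)-3-[2-(methoxymethoxy)-4-methylphenyl]but-2-en-1-yl phosphate
Conditions: ClP(O)(OEt)2 (1.2 equiv), Et3N (1.5 equiv), DMAP (10 mol%), CH2Cl2, 0 °C; used promptly
Reagents that add atoms: diethyl chlorophosphate 5, CCOP(=O)(Cl)OCC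
Why: Phosphorylation of the primary allylic alcohol (substitution at phosphorus with DMAP catalysis) installs the leaving group for SN2' substitution without touching the alkene geometry.

**Step 4**
Reactants: 6 diethyl (2Z)-3-[2-(methoxymethoxy)-4-methylphenyl]but-2-en-1-yl phosphate; 7 (1-ethoxycyclopropoxy)trimethylsilane
Product: 9 ethyl (4R)-4-[2-(methoxymethoxy)-4-methylphenyl]-4-methylhex-5-enoate, via zinc homoenolate 8 (not isolated)
Conditions: 7 (4 equiv), ZnCl2 (2 equiv), Et2O, rt, 1 h, volatiles removed; then 6, (CuOTf)2·C6H6 (2.5 mol%), chiral sulfonate-bearing imidazolinium salt (bidentate NHC precursor, 5.5 mol%), THF, −15 °C, 24 h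
Reagents that add atoms: (1-ethoxycyclopropoxy)trimethylsilane 7, CCOC1(CC1)O[Si](C)(C)C
Why: Proposed new method: copper-catalysed enantioselective SN2' allylic alkylation with a zinc homoenolate, in which the NHC–copper alkyl formed by transmetalation from 8 attacks the γ-carbon anti to the phosphate and reductive elimination from the σ-allyl copper species gives the branched product, so the ester β-carbon (normally electrophilic) is joined to the electrophilic allylic terminus and the chiral sulfonate-bridged NHC ligand sets the quaternary center C1 on the geometrically pure Z alkene; the closest known reactions are NHC–copper-catalysed asymmetric allylic alkylations of aryl/methyl-substituted allylic phosphates with dialkylzincs and the racemic copper-catalysed SN2' allylation of this same zinc homoenolate.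

**Step 5**
Reactants: 9 ethyl (4R)-4-[2-(methoxymethoxy)-4-methylphenyl]-4-methylhex-5-enoate
Product: 10 ethyl (4S)-4-[2-(methoxymethoxy)-4-methylphenyl]-4-methyl-5-oxohexanoate
Conditions: PdCl2 (10 mol%), CuCl (1 equiv), O2 (1 atm), DMF/H2O (7:1), rt
Reagents that add atoms: water, SMILES O
Why: Tsuji–Wacker oxidation, in which Markovnikov hydroxypalladation of the terminal vinyl group and β-hydride elimination give the methyl ketone, while the neighbouring quaternary carbon blocks alkene migration and is itself untouched (the descriptor changes only because of CIP priorities).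

**Step 6**
Reactants: 10 ethyl (4S)-4-[2-(methoxymethoxy)-4-methylphenyl]-4-methyl-5-oxohexanoate
Product: 12 (2R,3R)-3-[2-(methoxymethoxy)-4-methylphenyl]-2,3-dimethylcyclopentan-1-one, via cyclic enol ether 11 (not isolated)
Conditions: TiCl3 (8 equiv), LiAlH4 (4 equiv), Et3N (1 equiv), DME, reflux, 10 added over 20 h; then 1 M HCl, THF, 0 °C, 30 min
Reagents that add atoms: water, SMILES O
Why: McMurry keto ester cyclization, in which low-valent titanium reductively couples the ketone and ester carbonyl carbons to the five-membered enol ether 11, and cold acid hydrolysis then protonates C2 irreversibly from the face opposite the bulky aryl group on the adjacent quaternary carbon, placing the C2 methyl cis to the aryl group under kinetic control.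

**Step 7**
Reactants: 12 (2R,3R)-3-[2-(methoxymethoxy)-4-methylphenyl]-2,3-dimethylcyclopentan-1-one; 13 2,2'-methylenebis(4,4,5,5-tetramethyl-1,3,2-dioxaborolane)
Product: 15 2-[(E)-{(2S,3R)-3-[2-(methoxymethoxy)-4-methylphenyl]-2,3-dimethylcyclopentylidene}methyl]-4,4,5,5-tetramethyl-1,3,2-dioxaborolane, via lithiated diborylmethane 14 (not isolated)
Conditions: 13 (1.5 equiv), lithium 2,2,6,6-tetramethylpiperidide (1.5 equiv), THF, 0 °C, 15 min; then 12, −78 °C → rt
Reagents that add atoms: 2,2'-methylenebis(4,4,5,5-tetramethyl-1,3,2-dioxaborolane) 13, C(B1OC(C)(C)C(C)(C)O1)B1OC(C)(C)C(C)(C)O1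
Why: Boron-Wittig olefination, in which the weakly basic α-boryl carbanion 14 adds to the ketone and syn B–O elimination leaves the remaining boryl group on the side of the C4 methylene, away from the branched C2 (E isomer), while C2 is not epimerized because any competing deprotonation occurs at the unhindered C4 methylene.

**Step 8**
Reactants: 15 2-[(E)-{(2S,3R)-3-[2-(methoxymethoxy)-4-methylphenyl]-2,3-dimethylcyclopentylidene}methyl]-4,4,5,5-tetramethyl-1,3,2-dioxaborolane
Product: 17 2-[(1R,2R,3E)-3-(bromomethylidene)-1,2-dimethylcyclopentyl]-5-methylphenol, via alkenyl bromide MOM ether 16 (not isolated)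
Conditions: CuBr2 (3 equiv), MeOH/H2O (3:1), 70 °C, 12 h; then 2 M HCl, 50 °C, 2 h
Reagents that add atoms: copper dibromide CuBr2, [Cu+2].[Br-].[Br-]
Why: Copper-mediated halodeboronation converts the alkenyl C–B bond into C–Br with retention of alkene geometry, and the HBr released together with the added HCl removes the MOM acetal by methanolysis, with no stereocenter touched.

**Step 9**
Reactants: 17 2-[(1R,2R,3E)-3-(bromomethylidene)-1,2-dimethylcyclopentyl]-5-methylphenol
Product: 18 4-bromo-2-[(1R,2R,3E)-3-(bromomethylidene)-1,2-dimethylcyclopentyl]-5-methylphenol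
Conditions: N-bromosuccinimide (1.0 equiv), MeCN, 0 °C
Reagents that add atoms: N-bromosuccinimide, O=C1CCC(=O)N1Br
Why: Electrophilic aromatic bromination, in which the free phenol directs to the para position (also ortho to the ring methyl), the only unhindered activated site, while the electron-poor bromoalkene does not react.

**Compound list**
1 | 4,7-dimethylcoumarin | Cc1ccc2c(C)cc(=O)oc2c1 | starting material
2 | (2Z)-3-(2-hydroxy-4-methylphenyl)but-2-en-1-ol | Cc1cc(O)c(/C(C)=C\CO)cc1 | intermediate
3 | chloromethyl methyl ether | COCCl | starting material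
4 | (2Z)-3-[2-(methoxymethoxy)-4-methylphenyl]but-2-en-1-ol | Cc1cc(OCOC)c(/C(C)=C\CO)cc1 | intermediate
5 | diethyl chlorophosphate | CCOP(=O)(Cl)OCC | starting material
6 | diethyl (2Z)-3-[2-(methoxymethoxy)-4-methylphenyl]but-2-en-1-yl phosphate | Cc1cc(OCOC)c(/C(C)=C\COP(=O)(OCC)OCC)cc1 | intermediate
7 | (1-ethoxycyclopropoxy)trimethylsilane | CCOC1(CC1)O[Si](C)(C)C | starting material
8 | bis(3-ethoxy-3-oxopropyl)zinc (zinc homoenolate) | CCOC(=O)CC[Zn]CCC(=O)OCC | intermediate
9 | ethyl (4R)-4-[2-(methoxymethoxy)-4-methylphenyl]-4-methylhex-5-enoate | Cc1cc(OCOC)c([C@](C=C)(C)CCC(=O)OCC)cc1 | intermediate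
10 | ethyl (4S)-4-[2-(methoxymethoxy)-4-methylphenyl]-4-methyl-5-oxohexanoate | Cc1cc(OCOC)c([C@](C(C)=O)(C)CCC(=O)OCC)cc1 | intermediate
11 | 1-[(1R)-3-ethoxy-1,2-dimethylcyclopent-2-en-1-yl]-2-(methoxymethoxy)-4-methylbenzene | Cc1cc(OCOC)c([C@]2(C)CCC(OCC)=C2C)cc1 | intermediate
12 | (2R,3R)-3-[2-(methoxymethoxy)-4-methylphenyl]-2,3-dimethylcyclopentan-1-one | Cc1cc(OCOC)c([C@]2(C)CCC(=O)[C@@H]2C)cc1 | intermediate
13 | 2,2'-methylenebis(4,4,5,5-tetramethyl-1,3,2-dioxaborolane) | C(B1OC(C)(C)C(C)(C)O1)B1OC(C)(C)C(C)(C)O1 | starting material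
14 | [bis(4,4,5,5-tetramethyl-1,3,2-dioxaborolan-2-yl)methyl]lithium | [Li]C(B1OC(C)(C)C(C)(C)O1)B1OC(C)(C)C(C)(C)O1 | intermediate
15 | 2-[(E)-{(2S,3R)-3-[2-(methoxymethoxy)-4-methylphenyl]-2,3-dimethylcyclopentylidene}methyl]-4,4,5,5-tetramethyl-1,3,2-dioxaborolane | Cc1cc(OCOC)c([C@]2(C)CC/C(=C\B3OC(C)(C)C(C)(C)O3)[C@@H]2C)cc1 | intermediate
16 | 1-[(1R,2R,3E)-3-(bromomethylidene)-1,2-dimethylcyclopentyl]-2-(methoxymethoxy)-4-methylbenzene | Cc1cc(OCOC)c([C@]2(C)CC/C(=C\Br)[C@@H]2C)cc1 | intermediate
17 | 2-[(1R,2R,3E)-3-(bromomethylidene)-1,2-dimethylcyclopentyl]-5-methylphenol | Cc1cc(O)c([C@]2(C)CC/C(=C\Br)[C@@H]2C)cc1 | intermediate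
18 | 4-bromo-2-[(1R,2R,3E)-3-(bromomethylidene)-1,2-dimethylcyclopentyl]-5-methylphenol | Cc1cc(O)c([C@]2(C)CC/C(=C\Br)[C@@H]2C)cc1Br | target

**Step count and risks**
Total steps: 9. Longest linear sequence: 9 (1 → 18); reagents 8 and 14 are made in the flask within steps 4 and 7.

The three steps most likely to fail:

Step 4. The ester-chelated zinc homoenolate may transmetalate to copper too slowly, and the enantioselectivity on a Z-configured, ortho-alkoxyaryl phosphate is untested. The fallback keeps a homoenolate equivalent but changes the reagent class and catalyst system; it sets out from alcohol 4 and comes back at ester 9. Alcohol 4 is converted (MsCl, LiCl, 2,4,6-collidine, DMF, 0 °C) into 1-[(2Z)-4-chlorobut-2-en-2-yl]-2-(methoxymethoxy)-4-methylbenzene F1. Copper-catalysed asymmetric SN2' alkylation of F1 with the commercial acetal Grignard reagent 2-(1,3-dioxolan-2-yl)ethylmagnesium bromide (copper thiophene-2-carboxylate C5H3CuO2S 3 mol%, chiral phosphoramidite ligand 3.3 mol%, CH2Cl2, −78 °C) gives 2-{(3R)-3-[2-(methoxymethoxy)-4-methylphenyl]-3-methylpent-4-en-1-yl}-1,3-dioxolane F2. Acetal hydrolysis (pyridinium p-toluenesulfonate, acetone/H2O, 50 °C) gives (4R)-4-[2-(methoxymethoxy)-4-methylphenyl]-4-methylhex-5-enal F3, and oxidative esterification (I2, KOH, EtOH, 0 °C) returns 9.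

Step 6. The ketone is flanked by a quaternary carbon, the conditions are harsh for the MOM ether, and the C2 configuration depends on the facial selectivity of one protonation (the wanted isomer, C2 methyl cis to aryl, is expected to be the less stable one, so the hydrolysis must stay cold and short). The fallback sets out from ester 9 (step 5 is then skipped) and comes back at ketone 12. Intramolecular Kulinkovich cyclopropanation (Ti(OiPr)4, cyclopentylmagnesium chloride, THF, rt) gives (4R)-4-[2-(methoxymethoxy)-4-methylphenyl]-4-methylbicyclo[3.1.0]hexan-1-ol F4. Oxidative ring opening of the cyclopropanol (Pd(OAc)2 10 mol%, pyridine, O2, toluene, 80 °C) gives (3S)-3-[2-(methoxymethoxy)-4-methylphenyl]-3-methyl-2-methylidenecyclopentan-1-one F5. Hydrogenation (H2 1 atm, Pd/C, EtOAc, 0 °C) adds hydrogen to the exocyclic alkene from the face opposite the aryl group and gives 12.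

Step 7. Addition to the hindered ketone may lose out to enolization, and the E/Z ratio of the alkenyl boronate is not assured. The fallback sets out from ketone 12 and comes back at boronate 15. Non-basic methylenation (Zn, CH2Br2, TiCl4, THF/CH2Cl2, 0 °C → rt) gives 1-[(1R,2S)-1,2-dimethyl-3-methylidenecyclopentyl]-2-(methoxymethoxy)-4-methylbenzene F6. Cross-metathesis of F6 with 2-ethenyl-4,4,5,5-tetramethyl-1,3,2-dioxaborolane (second-generation Hoveyda–Grubbs catalyst 10 mol%, CH2Cl2, 40 °C) places the boryl group on the less hindered side and gives 15.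

**Further compounds**
F1 | step 4 | 1-[(2Z)-4-chlorobut-2-en-2-yl]-2-(methoxymethoxy)-4-methylbenzene | Cc1cc(OCOC)c(/C(C)=C\CCl)cc1
F2 | step 4 | 2-{(3R)-3-[2-(methoxymethoxy)-4-methylphenyl]-3-methylpent-4-en-1-yl}-1,3-dioxolane | Cc1cc(OCOC)c([C@](C=C)(C)CCC2OCCO2)cc1
F3 | step 4 | (4R)-4-[2-(methoxymethoxy)-4-methylphenyl]-4-methylhex-5-enal | Cc1cc(OCOC)c([C@](C=C)(C)CCC=O)cc1
F4 | step 6 | (4R)-4-[2-(methoxymethoxy)-4-methylphenyl]-4-methylbicyclo[3.1.0]hexan-1-ol | Cc1cc(OCOC)c([C@]2(C)CCC3(O)CC23)cc1
F5 | step 6 | (3S)-3-[2-(methoxymethoxy)-4-methylphenyl]-3-methyl-2-methylidenecyclopentan-1-one | Cc1cc(OCOC)c([C@]2(C)CCC(=O)C2=C)cc1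
F6 | step 7 | 1-[(1R,2S)-1,2-dimethyl-3-methylidenecyclopentyl]-2-(methoxymethoxy)-4-methylbenzene | Cc1cc(OCOC)c([C@]2(C)CCC(=C)[C@@H]2C)cc1
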